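**Assumption:** Emmaosunin (5-hydroxy-3,6,7,8,3'-pentamethoxyflavone) has no stereocenters, so the "single enantiomer" label is moot. 1,2,3,4-Tetramethoxybenzene, methyl 3-methoxybenzoate and methyl methoxyacetate are taken as commercial.

## Retrosynthetic overview
- Target **1** comes from the 5-OH/5-OMe switch of 3,5,6,7,8,3'-hexamethoxyflavone **2**, by chelation-controlled 5-O-demethylation at the end.
- The key step is a one-pot Simonis-type annulation. Phenol **3** (2,3,4,5-tetramethoxyphenol) and the α-methoxy-β-ketoester **4** form the C4a–C4 bond and the pyranone ring in one operation, so the 3-OMe and the C2 aryl group come in already in place.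
- **3** comes from symmetric 1,2,3,4-tetramethoxybenzene **5** by lithiation, borylation and oxidation. **4** comes from a crossed Claisen of methyl 3-methoxybenzoate **6** with methyl methoxyacetate **7**.
- Ring order: the A ring is already aromatic in **5**, and the pyranone C ring is closed in the Simonis step. The B ring comes in with **4**.

## Route

**Step 1**
Reactants: **5** 1,2,3,4-tetramethoxybenzene
Product: **3** 2,3,4,5-tetramethoxyphenol
Conditions: (i) n-BuLi, TMEDA, THF, 0 °C to rt; (ii) B(OMe)3, −78 °C to rt; (iii) 30% H2O2, 1 M NaOH, 0 °C; Na2S2O3 work-up
Reagents that add atoms: hydrogen peroxide (OO) supplies the phenolic O.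
Why: Directed ortho-metalation at C5 (C5 and C6 are equivalent by symmetry, so there is no regiochemical issue), followed by boronate oxidation, converts Ar–H to Ar–OH. No stereocenter is formed.

**Step 2**
Reactants: **6** methyl 3-methoxybenzoate, **7** methyl methoxyacetate
Product: **4** methyl 2-methoxy-3-(3-methoxyphenyl)-3-oxopropanoate
Conditions: LDA (2.2 equiv), **7** (2.2 equiv), THF, −78 °C; add **6** (1 equiv), warm to 0 °C; aq. NH4Cl
Reagents that add atoms: none
Why: Crossed Claisen condensation. The aryl ester cannot enolize, and deprotonation of the acidic product β-ketoester by the second equivalent of enolate drives the reaction. No stereocenter is formed (the product is largely enolized and the α-carbon is not configurationally relevant).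

**Step 3**
Reactants: **3** 2,3,4,5-tetramethoxyphenol, **4** β-ketoester
Product: **2** 3,5,6,7,8,3'-hexamethoxyflavone
Conditions: Eaton's reagent (P2O5/MsOH), 60–70 °C, N2, 2–4 h; pour onto ice, NaHCO3
Reagents that add atoms: none
Why: Proposed new method: this extends the Simonis chromone synthesis (phenol + β-ketoester under P2O5), which normally uses simple phenols and β-ketoesters. The ester carbonyl (via an acylium or acylketene equivalent) acylates the only free ring carbon, C6, which is ortho to the OH and ortho and para to OMe groups and so very nucleophilic. The phenol oxygen then condenses onto the aryl ketone, and loss of H2O and MeOH gives the 2-aryl-3-methoxychromone. The closest known reactions are the Simonis chromone cyclization, with the Pechmann coumarin synthesis as the competing pathway. The product is planar and achiral.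

**Step 4**
Reactants: **2** hexamethoxyflavone
Product: **1** Emmaosunin
Conditions: BCl3 (1.1–1.3 equiv), CH2Cl2, −78 to 0 °C, 1 h; quench with MeOH then aq. NaHCO3
Reagents that add atoms: none (the Cl ends up in MeCl and boron salts, not in the product).
Why: Lewis-acid cleavage of the 5-OMe is selective because it forms a six-membered B–O chelate with the C4 carbonyl, as in the known conversion of nobiletin to 5-demethylnobiletin. The 3-OMe, 6-OMe, 7-OMe, 8-OMe and 3'-OMe groups lack this chelation and survive at low temperature. No stereocenter is involved.

## Consistency checks
- Step 3 atom balance: **3** C10H14O5 + **4** C12H14O5 = C22H28O10. Product **2** is C21H22O8, so the loss is CH6O2 = MeOH + H2O. ✓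
- Step 4: **2** C21H22O8 minus CH2 gives C20H20O8, which is **1**. ✓
- The ring pattern is correct:
  - B ring: 3-methoxyphenyl at C2.
  - C ring: pyranone with 3-OMe and 4-C=O.
  - A ring: 5-OH and 6-, 7-, 8-OMe, with C8a–O from the phenol oxygen of **3**.
  - The 5-position comes from the C5-OMe of the phenol after chelation-controlled demethylation.
- Protecting groups: the aryl methyl ethers survive n-BuLi, LDA and MsOH at ≤70 °C. BCl3 at ≤0 °C cleaves only the chelated 5-OMe.

## Compound list
1 | Emmaosunin (5-hydroxy-3,6,7,8,3'-pentamethoxyflavone; achiral) | COc1cccc(-c2oc3c(OC)c(OC)c(OC)c(O)c3c(=O)c2OC)c1 | target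
2 | 3,5,6,7,8,3'-hexamethoxyflavone | COc1cccc(-c2oc3c(OC)c(OC)c(OC)c(OC)c3c(=O)c2OC)c1 | intermediate
3 | 2,3,4,5-tetramethoxyphenol | Oc1cc(OC)c(OC)c(OC)c1OC | intermediate
4 | methyl 2-methoxy-3-(3-methoxyphenyl)-3-oxopropanoate | COC(=O)C(OC)C(=O)c1cccc(OC)c1 | intermediate
5 | 1,2,3,4-tetramethoxybenzene | COc1ccc(OC)c(OC)c1OC | starting material
6 | methyl 3-methoxybenzoate | COC(=O)c1cccc(OC)c1 | starting material
7 | methyl methoxyacetate | COCC(=O)OC | starting material

**Total steps:** 4 (1 → 3 → 2 → target, plus the separate Claisen step that makes 4).
**Longest linear sequence:** 3 steps (5 → 3 → 2 → 1).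

## Three steps most likely to fail
1. **Step 3 (Simonis annulation).** The Pechmann pathway could give the 4-aryl-3-methoxycoumarin instead, or the electron-rich phenol could decompose in strong acid.
   - Fallback: change to a stepwise route. Do a Hoesch acylation of **3** with methoxyacetonitrile (ZnCl2/HCl) to give the 2-hydroxy-ω-methoxyacetophenone, then aroylate with 3-methoxybenzoyl chloride, rearrange to the 1,3-diketone (Baker–Venkataraman) and cyclodehydrate with acid.
2. **Step 4 (regioselective 5-demethylation).** Over-cleavage at the 3-OMe or 6-OMe, or an inseparable mixture, could result.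
   - Fallback: exhaustively demethylate **2** with BBr3, then re-methylate with MeI/K2CO3 in acetone, which leaves the chelated 5-OH free. Then separate the product from any under-methylated material.
3. **Step 1 (lithiation and oxidation).** Lithiation of **5** may be sluggish (only one ortho-OMe), and the electron-rich tetramethoxyphenol is prone to air oxidation to a quinone.
   - Fallback: formylate **5** (Rieche, Cl2CHOMe/TiCl4), then do a Baeyer–Villiger/Dakin oxidation with mCPBA and hydrolyze the formate.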